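Numbering: 1-aryl-1,2-dihydronaphthalene. C1 carries ring C (3,4-dimethoxyphenyl), C2 the CH2OH, C3 the CHO, and C4 is the vinyl CH. Ring A is C4a–C8a with C7-OH and C8-OMe; ring B is C1–C4 plus C4a and C8a.
Enabling feature: C1 and C4, the two ends of the four-carbon bridge of ring B, are both bonded directly to ring A (at C8a and C4a). Putting water back across C3=C4 (OH on C4) makes ring B the [4+2] adduct of a ring-A hydroxy-o-quinodimethane and a C2=C3 alkene.
Cuts: first C3=C4 back to the C4 carbinol and CHO back to CO2Me. Next C1–C2 and C3–C4 together. Last C8a–C1 (aryl–benzyl coupling) in the diene half and C2=C3 (olefination) in the dienophile.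
Forward: rings A (vanillin) and C (3,4-dimethoxybenzyl chloride) are bought and joined through the C1 methylene. Ring B closes last, in one photochemical step. Dehydration, ester-to-aldehyde adjustment and two deprotections finish the synthesis.
Stereochemistry: the 1,2-trans relation comes from the outward aryl group of the dienol, the (E)-alkene and the ester-endo approach. The absolute sense (1S,2R) comes from a titanium TADDOLate. C3 and C4 are also set but vanish on dehydration.

Key step: step 6

Assumption: one enantiomer of the TADDOL ligand is taken to give the (1S,2R,3S,4S) cycloadduct; both are equally available, and the sense of induction is to be established on the first run.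

Step 1
Reactants: 1 vanillin
Product: 2 4-isopropoxy-3-methoxybenzaldehyde
Conditions: 2-bromopropane, K2CO3, DMF, 70 °C
Reagents that add atoms: 2-bromopropane, CC(C)Br
Why: Williamson ether synthesis on the acidic para-formyl phenol; the isopropyl ether withstands organolithium, organozinc, titanium alkoxide and hydride reagents, directs lithiation only weakly, and can later be cleaved beside methyl ethers.

Step 2
Reactants: 2 4-isopropoxy-3-methoxybenzaldehyde
Product: 6 2-iodo-4-isopropoxy-3-methoxybenzaldehyde, via lithium α-amino alkoxide 3 (not isolated), via C2-lithiated α-amino alkoxide 4 (not isolated), via C2-iodinated α-amino alkoxide 5 (not isolated)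
Conditions: Me2NCH2CH2N(Li)Me (from Me2NCH2CH2NHMe, n-BuLi), THF, −20 °C; n-BuLi, −20 °C; I2, −78 °C → rt; H2O
Reagents that add atoms: iodine, II
Why: Directed ortho-metalation with in situ aldehyde protection: the lithium amide adds to the formyl group, the chelating α-amino alkoxide 3 and the neighbouring methoxy group together guide n-BuLi to the carbon between them while the bulky isopropoxy group keeps its own ortho position quiet, and iodine quench followed by hydrolysis of 5 returns the aldehyde.

Step 3
Reactants: 7 3,4-dimethoxybenzyl chloride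
Product: 8 (3,4-dimethoxybenzyl)zinc chloride (titrated THF solution holding LiCl)
Conditions: Zn dust, LiCl, THF, 25 °C
Reagents that add atoms: zinc, [Zn]
Why: LiCl-assisted direct insertion of zinc into a benzylic C–Cl bond is a standard preparation of benzylic zinc chlorides that runs at room temperature, tolerates electron-rich rings and, on slow addition of 7, keeps Wurtz-type dimerisation down.

Step 4
Reactants: 6 2-iodo-4-isopropoxy-3-methoxybenzaldehyde; 8 (3,4-dimethoxybenzyl)zinc chloride
Product: 9 2-(3,4-dimethoxybenzyl)-4-isopropoxy-3-methoxybenzaldehyde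
Conditions: Pd(OAc)2 (2 mol %), SPhos (4 mol %), THF, 25 °C
Reagents that add atoms: none
Why: Negishi cross-coupling: zerovalent palladium inserts readily into the C–I bond, the bulky electron-rich biarylphosphine carries the doubly ortho-substituted arylpalladium species through transmetalation and reductive elimination, and the benzylzinc chloride is too mild to add to the aldehyde at this temperature.

Step 5
Reactants: 10 (tert-butyldimethylsilyloxy)acetaldehyde; 11 methyl (triphenylphosphoranylidene)acetate
Product: 12 methyl (E)-4-(tert-butyldimethylsilyloxy)but-2-enoate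
Conditions: CH2Cl2, rt
Reagents that add atoms: none
Why: Wittig olefination with an ester-stabilised ylide is reliably (E)-selective with unbranched aldehydes and leaves the silyl ether alone.

Step 6
Reactants: 9 2-(3,4-dimethoxybenzyl)-4-isopropoxy-3-methoxybenzaldehyde; 12 methyl (E)-4-(tert-butyldimethylsilyloxy)but-2-enoate
Product: 14 methyl (1S,2R,3S,4S)-2-[(tert-butyldimethylsilyloxy)methyl]-1-(3,4-dimethoxyphenyl)-4-hydroxy-7-isopropoxy-8-methoxy-1,2,3,4-tetrahydronaphthalene-3-carboxylate (1,2-trans/2,3-trans/3,4-cis), via outward-outward hydroxy-o-quinodimethane 13 (not isolated)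
Conditions: Ti(OiPr)4 (2 equiv), TADDOL (2.2 equiv) of the handedness required for 14, toluene, rt, 30 min; then 9, 12, hν (365 nm), degassed, rt
Reagents that add atoms: none
Why: Light of 365 nm excites the aldehyde, whose carbonyl oxygen pulls a hydrogen atom off the doubly benzylic C1 methylene (1,5-hydrogen transfer), and the biradical relaxes to the hydroxy-o-quinodimethane 13; only the isomer with OH and aryl both turned outward is long-lived, the others falling back to 9, and titanium captures it as a dienolate. The closest known reaction type is the Ti(OiPr)4/TADDOL-mediated enantioselective photoenolization/Diels–Alder reaction of electron-rich 2-alkylbenzaldehydes with unsaturated esters and lactones, backed by the long-known trapping of 2-benzylbenzaldehyde photoenols with acrylates and fumarates. Ring B closes by an intermolecular, concerted, suprafacial [4+2] cycloaddition that restores the aromaticity of ring A, C1 bonding to the β-carbon of 12 (C2) and C4 to its α-carbon (C3). C1 and C4 end up cis because both outward groups stay on one face of the diene, C2 and C3 end up trans because the (E)-geometry of 12 is carried over, and the ester-endo approach, held in place by the ester carbonyl and the dienolate oxygen sharing one titanium centre, puts CO2Me cis to the C4 hydroxyl and so CH2OTBS trans to the C1 aryl group. The absolute configuration (1S,2R,3S,4S) is decided by the twofold-symmetric TADDOLate, whose aryl groups leave only one face of the bound enoate open. The selectivity most needed is the regiochemistry, since the C1 aryl group by itself would draw the ester to C2: the much stronger oxygen donor at C4 places the largest HOMO coefficient on C1, and the titanium bridge can only deliver the ester-bearing carbon to C4.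

Step 7
Reactants: 14 the (1S,2R,3S,4S) cycloadduct
Product: 16 methyl (1S,2R)-2-[(tert-butyldimethylsilyloxy)methyl]-1-(3,4-dimethoxyphenyl)-7-isopropoxy-8-methoxy-1,2-dihydronaphthalene-3-carboxylate, via C4 mesylate 15 (not isolated)
Conditions: MsCl, Et3N, CH2Cl2, 0 °C; then DBU, rt
Reagents that add atoms: none
Why: Mesylation followed by base-induced β-elimination (E2 or E1cB): H3 is acidified by the ester and lies anti to the C4 leaving group, which is also para-alkoxybenzylic, whereas H1 and H2 are not activated, so the C1 and C2 centres are kept.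

Step 8
Reactants: 16 the (1S,2R) enoate
Product: 17 [(1S,2R)-2-[(tert-butyldimethylsilyloxy)methyl]-1-(3,4-dimethoxyphenyl)-7-isopropoxy-8-methoxy-1,2-dihydronaphthalen-3-yl]methanol
Conditions: i-Bu2AlH, CH2Cl2, −78 °C; aq. potassium sodium tartrate
Reagents that add atoms: none
Why: 1,2-Reduction of the α,β-unsaturated ester with i-Bu2AlH at low temperature is the standard route to allylic alcohols, and silyl, isopropyl and methyl ethers are inert to it.

Step 9
Reactants: 17 the (1S,2R) allylic alcohol
Product: 18 (1S,2R)-2-[(tert-butyldimethylsilyloxy)methyl]-1-(3,4-dimethoxyphenyl)-7-isopropoxy-8-methoxy-1,2-dihydronaphthalene-3-carbaldehyde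
Conditions: MnO2 (activated, excess), CH2Cl2, rt
Reagents that add atoms: none
Why: MnO2 oxidation, selective for allylic and benzylic-type alcohols, stops at the enal, and the silyl ether still on the C2 arm rules out lactol formation and over-oxidation to a lactone.

Step 10
Reactants: 18 the (1S,2R) silyl-protected enal
Product: 19 (1S,2R)-1-(3,4-dimethoxyphenyl)-2-(hydroxymethyl)-7-isopropoxy-8-methoxy-1,2-dihydronaphthalene-3-carbaldehyde
Conditions: HF·pyridine, pyridine, THF, 0 °C → rt
Reagents that add atoms: none
Why: Fluoride-induced cleavage of a primary silyl ether is driven by the strong Si–F bond, and pyridine-buffered HF is neither basic nor acidic enough to touch the enal, the aryl ethers or the two stereocentres.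

Step 11
Reactants: 19 the (1S,2R) hydroxy enal isopropyl ether
Product: 20 vitekwangin B, (1S,2R)-1-(3,4-dimethoxyphenyl)-7-hydroxy-2-(hydroxymethyl)-8-methoxy-1,2-dihydronaphthalene-3-carbaldehyde
Conditions: BCl3 (1 M in CH2Cl2, 3–4 equiv), CH2Cl2, −78 → 0 °C; H2O
Reagents that add atoms: none
Why: Lewis-acid dealkylation of an aryl isopropyl ether: BCl3 binds the ether oxygen and chloride takes the secondary alkyl group far faster than a methyl group, a selectivity well established for ortho-methoxy isopropoxyarenes including aldehydes, while the primary alcohol is merely held as a borate ester until the aqueous quench.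

Compound list
1 | vanillin | COc1cc(C=O)ccc1O | starting material
2 | 4-isopropoxy-3-methoxybenzaldehyde | COc1cc(C=O)ccc1OC(C)C | intermediate
3 | lithium α-amino alkoxide from 2 and lithium N,N,N'-trimethylethylenediamide | COc1cc(C([O-])N(C)CCN(C)C)ccc1OC(C)C.[Li+] | intermediate
4 | C2-lithiated α-amino alkoxide | COc1c([Li])c(C([O-])N(C)CCN(C)C)ccc1OC(C)C.[Li+] | intermediate
5 | C2-iodinated α-amino alkoxide | COc1c(I)c(C([O-])N(C)CCN(C)C)ccc1OC(C)C.[Li+] | intermediate
6 | 2-iodo-4-isopropoxy-3-methoxybenzaldehyde | COc1c(I)c(C=O)ccc1OC(C)C | intermediate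
7 | 3,4-dimethoxybenzyl chloride | COc1ccc(CCl)cc1OC | starting material
8 | (3,4-dimethoxybenzyl)zinc chloride | COc1ccc(C[Zn]Cl)cc1OC | intermediate
9 | 2-(3,4-dimethoxybenzyl)-4-isopropoxy-3-methoxybenzaldehyde | CC(C)Oc1ccc(C=O)c(Cc2ccc(OC)c(OC)c2)c1OC | intermediate
10 | (tert-butyldimethylsilyloxy)acetaldehyde | CC(C)(C)[Si](C)(C)OCC=O | starting material
11 | methyl (triphenylphosphoranylidene)acetate | COC(=O)C=P(c1ccccc1)(c1ccccc1)c1ccccc1 | starting material
12 | methyl (E)-4-(tert-butyldimethylsilyloxy)but-2-enoate | COC(=O)/C=C/CO[Si](C)(C)C(C)(C)C | intermediate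
13 | hydroxy-o-quinodimethane with OH and aryl both outward (drawn as the free dienol; bound to titanium through oxygen in the flask) | O/C=C1\C=CC(OC(C)C)=C(OC)/C1=C\c1ccc(OC)c(OC)c1 | intermediate
14 | methyl (1S,2R,3S,4S)-2-[(tert-butyldimethylsilyloxy)methyl]-1-(3,4-dimethoxyphenyl)-4-hydroxy-7-isopropoxy-8-methoxy-1,2,3,4-tetrahydronaphthalene-3-carboxylate | COc1ccc([C@H]2c3c(ccc(OC(C)C)c3OC)[C@@H](O)[C@@H](C(=O)OC)[C@@H]2CO[Si](C)(C)C(C)(C)C)cc1OC | intermediate
15 | C4 methanesulfonate of 14 | COc1ccc([C@H]2c3c(ccc(OC(C)C)c3OC)[C@@H](OS(C)(=O)=O)[C@@H](C(=O)OC)[C@@H]2CO[Si](C)(C)C(C)(C)C)cc1OC | intermediate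
16 | methyl (1S,2R)-2-[(tert-butyldimethylsilyloxy)methyl]-1-(3,4-dimethoxyphenyl)-7-isopropoxy-8-methoxy-1,2-dihydronaphthalene-3-carboxylate | COc1ccc([C@H]2c3c(ccc(OC(C)C)c3OC)C=C(C(=O)OC)[C@@H]2CO[Si](C)(C)C(C)(C)C)cc1OC | intermediate
17 | [(1S,2R)-2-[(tert-butyldimethylsilyloxy)methyl]-1-(3,4-dimethoxyphenyl)-7-isopropoxy-8-methoxy-1,2-dihydronaphthalen-3-yl]methanol | COc1ccc([C@H]2c3c(ccc(OC(C)C)c3OC)C=C(CO)[C@@H]2CO[Si](C)(C)C(C)(C)C)cc1OC | intermediate
18 | (1S,2R)-2-[(tert-butyldimethylsilyloxy)methyl]-1-(3,4-dimethoxyphenyl)-7-isopropoxy-8-methoxy-1,2-dihydronaphthalene-3-carbaldehyde | COc1ccc([C@H]2c3c(ccc(OC(C)C)c3OC)C=C(C=O)[C@@H]2CO[Si](C)(C)C(C)(C)C)cc1OC | intermediate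
19 | (1S,2R)-1-(3,4-dimethoxyphenyl)-2-(hydroxymethyl)-7-isopropoxy-8-methoxy-1,2-dihydronaphthalene-3-carbaldehyde | COc1ccc([C@H]2c3c(ccc(OC(C)C)c3OC)C=C(C=O)[C@@H]2CO)cc1OC | intermediate
20 | vitekwangin B | COc1ccc([C@H]2c3c(ccc(O)c3OC)C=C(C=O)[C@@H]2CO)cc1OC | target

Total step count: 11. Longest linear sequence: 9 (steps 1, 2, 4, 6, 7, 8, 9, 10, 11, from vanillin); steps 3 and 5 are one-step side branches.

Steps most likely to fail

Step 6. The TADDOLate may discriminate poorly between the two faces when the dienol terminus carries an aryl group pressed against the C8 methoxy group. Capture by a β-substituted enoate may also be slow enough for the dienol to fall back to 9. Ester exchange with isopropoxide on titanium would do no harm, because step 8 reduces either ester to 17.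
Fallback: stereocontrol by the ligand is given up for a resolution that costs no extra leaving-group step. Setting out from 9 and 12, the irradiation is run with Ti(OiPr)4 alone, the well-tried racemic form of the reaction. This should give 14 together with its mirror image, the ent-cycloadduct F1. Steglich esterification of the C4 hydroxyl with (S)-O-methylmandelic acid (DCC, DMAP, CH2Cl2) turns the pair into two diastereomers, the wanted mandelate ester F2 and the unwanted mandelate ester F3. These are separated by chromatography or crystallisation. DBU then expels the mandelate from F2 by β-elimination, and the route is rejoined at 16.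

Step 11. The crowded C8 methyl ether, flanked on both sides and next to the freshly formed aryloxyborane, may be lost in competition. The Lewis acid bound to the enal may also trigger ionisation or aromatisation of ring B.
Fallback: the phenol protecting group is exchanged while the molecule is still a simple benzaldehyde. Setting out from 9, BCl3 in CH2Cl2 frees the phenolic aldehyde F4, and i-Pr3SiCl/imidazole in DMF converts it into the triisopropylsilyl ether F5. Irradiation of F5 with 12 under the conditions of step 6 passes through the silyl-protected photoenol F6 to the silyl-protected cycloadduct F7. As in steps 7 to 9, this goes through the mesylate F8 to the bis-silyl enoate F9, is reduced to the bis-silyl allylic alcohol F10, and is oxidised to the bis-silyl enal F11. One treatment with Bu4NF buffered with AcOH (THF, 0 °C) removes both silyl groups and reaches 20, so no Lewis acid ever meets the enal.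

Step 4. Transmetalation and reductive elimination at the doubly ortho-substituted arylpalladium centre may be slow. Homocoupling of the electron-rich benzylzinc reagent and reduction of the C–I bond could then take over.
Fallback: the polarity of the coupling is reversed, so no benzylic organometallic is needed. Setting out from 6, Miyaura borylation (B2pin2, PdCl2(dppf), KOAc, dioxane, 80 °C) gives the pinacol boronate F12. Suzuki–Miyaura coupling of F12 with the benzyl chloride 7 itself (PdCl2(dppf), K3PO4, THF–H2O, 65 °C) comes back to the route at 9 and makes step 3 unnecessary.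

Further compounds
F1 | step 6 | ent-cycloadduct, the (1R,2S,3R,4R) mirror image of 14 | COc1ccc([C@@H]2c3c(ccc(OC(C)C)c3OC)[C@H](O)[C@H](C(=O)OC)[C@H]2CO[Si](C)(C)C(C)(C)C)cc1OC
F2 | step 6 | wanted mandelate ester, C4 (S)-O-methylmandelate of 14 | COc1ccc([C@H]2c3c(ccc(OC(C)C)c3OC)[C@@H](OC(=O)[C@@H](OC)c3ccccc3)[C@@H](C(=O)OC)[C@@H]2CO[Si](C)(C)C(C)(C)C)cc1OC
F3 | step 6 | unwanted mandelate ester, C4 (S)-O-methylmandelate of F1 | COc1ccc([C@@H]2c3c(ccc(OC(C)C)c3OC)[C@H](OC(=O)[C@@H](OC)c3ccccc3)[C@H](C(=O)OC)[C@H]2CO[Si](C)(C)C(C)(C)C)cc1OC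
F4 | step 11 | phenolic aldehyde, 2-(3,4-dimethoxybenzyl)-4-hydroxy-3-methoxybenzaldehyde | COc1ccc(Cc2c(C=O)ccc(O)c2OC)cc1OC
F5 | step 11 | triisopropylsilyl ether, 2-(3,4-dimethoxybenzyl)-3-methoxy-4-(triisopropylsilyloxy)benzaldehyde | COc1ccc(Cc2c(C=O)ccc(O[Si](C(C)C)(C(C)C)C(C)C)c2OC)cc1OC
F6 | step 11 | silyl-protected photoenol (OH and aryl outward) | O/C=C1\C=CC(O[Si](C(C)C)(C(C)C)C(C)C)=C(OC)/C1=C\c1ccc(OC)c(OC)c1
F7 | step 11 | silyl-protected cycloadduct, (1S,2R,3S,4S), C7 triisopropylsilyl analogue of 14 | COc1ccc([C@H]2c3c(ccc(O[Si](C(C)C)(C(C)C)C(C)C)c3OC)[C@@H](O)[C@@H](C(=O)OC)[C@@H]2CO[Si](C)(C)C(C)(C)C)cc1OC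
F8 | step 11 | mesylate of F7 | COc1ccc([C@H]2c3c(ccc(O[Si](C(C)C)(C(C)C)C(C)C)c3OC)[C@@H](OS(C)(=O)=O)[C@@H](C(=O)OC)[C@@H]2CO[Si](C)(C)C(C)(C)C)cc1OC
F9 | step 11 | bis-silyl enoate, (1S,2R) | COc1ccc([C@H]2c3c(ccc(O[Si](C(C)C)(C(C)C)C(C)C)c3OC)C=C(C(=O)OC)[C@@H]2CO[Si](C)(C)C(C)(C)C)cc1OC
F10 | step 11 | bis-silyl allylic alcohol, (1S,2R) | COc1ccc([C@H]2c3c(ccc(O[Si](C(C)C)(C(C)C)C(C)C)c3OC)C=C(CO)[C@@H]2CO[Si](C)(C)C(C)(C)C)cc1OC
F11 | step 11 | bis-silyl enal, (1S,2R) | COc1ccc([C@H]2c3c(ccc(O[Si](C(C)C)(C(C)C)C(C)C)c3OC)C=C(C=O)[C@@H]2CO[Si](C)(C)C(C)(C)C)cc1OC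
F12 | step 4 | pinacol boronate, 4-isopropoxy-3-methoxy-2-(4,4,5,5-tetramethyl-1,3,2-dioxaborolan-2-yl)benzaldehyde | CC(C)Oc1ccc(C=O)c(B2OC(C)(C)C(C)(C)O2)c1OC
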